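## Retrosynthetic overview

1. Feature: C10 sits in both the lactone ring O–C2(=O)–C1–C10–C9–C8 and ring B (C10–C5–C6–C7–C8–C9), and its two arms C1–C2 and C9–C11 have the same length and both end in a carbonyl carbon. C10 is therefore carried as an achiral C(CH3)(CH2CHO)2 unit, cut out of a cyclopentene, until ring B closes.
2. Target ⇒ bridged lactol aldehyde 20: C2 lactol → δ-lactone (oxidation), γ-lactone → C3 allyl ester + C6 silyl ether, side chain C12–C16 from the C11 aldehyde (enolate aldol, then chelate-controlled methyl addition).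
3. 20 ⇒ keto-dialdehyde γ-lactone 18: proline aldol C9→C8 (ring B) with capture of the C8 hydroxyl by the other arm (O–C2, lactol ring).
4. 18 ⇒ acid 14 (C6 by hydrogenation of an enol lactone) ⇒ Ireland–Claisen of isobutyrate 11 (C5) ⇒ enone 8 from aldehyde 6 and ketone 7; 6 from ester 1 by methylation and ozonolysis/acetalisation.
5. Ring order: γ-lactone (steps 9–11, temporary), then ring B and the lactol ring together (step 13); the lactol becomes the δ-lactone in step 20.

Key step: step 13

Remarks before the steps: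
- Numbering used in names: side chain C9–C11(OH)–C12–C13(CH3)(OH)–C14=C15; acid arm C5–C4(CH3)2–C3. The target is 5R,6R,8S,9S,10R,11S,13R.
- Assumption: in the oxazaborolidine reduction (step 6) the quaternary ketal carbon acts as the large ketone substituent; if the sense proved opposite, the antipodal catalyst would be used.
- C2 in 20, 21, 23–28 may be either anomer; it becomes sp2 in 29.

## Route

Step 1
Reactants: 1 methyl cyclopent-3-ene-1-carboxylate
Product: 2 methyl 1-methylcyclopent-3-ene-1-carboxylate
Conditions: LiN(i-Pr)2, THF, −78 °C; MeI, −78 → 23 °C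
Reagents that add atoms: iodomethane (CI)
Why: Ester enolate alkylation; the new quaternary carbon (future C10) lies on the mirror plane of the ring and is not stereogenic.

Step 2
Reactants: 2 methyl 1-methylcyclopent-3-ene-1-carboxylate
Product: 4 methyl 4,4-dimethoxy-2-(2,2-dimethoxyethyl)-2-methylbutanoate, via dialdehyde 3 (not isolated)
Conditions: O3, CH2Cl2/MeOH, −78 °C; Me2S, −78 → 23 °C; then HC(OMe)3, TsOH (cat.), 23 °C
Reagents that add atoms: ozone ([O-][O+]=O); trimethyl orthoformate (COC(OC)OC)
Why: Ozonolysis with reductive work-up followed by acid-catalysed acetalisation should give both arms as identical dimethyl acetals, so C10 stays non-stereogenic and no alkene is left to compete in the hydrogenation of step 11.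

Step 3
Reactants: 4 methyl 4,4-dimethoxy-2-(2,2-dimethoxyethyl)-2-methylbutanoate
Product: 5 4,4-dimethoxy-2-(2,2-dimethoxyethyl)-2-methylbutan-1-ol
Conditions: LiAlH4, THF, 0 °C
Reagents that add atoms: none
Why: Hydride reduction of the neopentyl ester to the primary alcohol; acetals are inert to LiAlH4.

Step 4
Reactants: 5 4,4-dimethoxy-2-(2,2-dimethoxyethyl)-2-methylbutan-1-ol
Product: 6 4,4-dimethoxy-2-(2,2-dimethoxyethyl)-2-methylbutanal
Conditions: TEMPO (10 mol%), PhI(OAc)2, CH2Cl2, 23 °C
Reagents that add atoms: none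
Why: Oxoammonium (TEMPO) oxidation of a primary alcohol; the aldehyde has no α-hydrogen and cannot enolise or over-oxidise under these conditions.

Step 5
Reactants: 6 4,4-dimethoxy-2-(2,2-dimethoxyethyl)-2-methylbutanal; 7 3,3-dimethoxybutan-2-one
Product: 8 (E)-6-(2,2-dimethoxyethyl)-2,2,8,8-tetramethoxy-6-methyloct-4-en-3-one
Conditions: KOH, MeOH, 50 °C
Reagents that add atoms: none
Why: Claisen–Schmidt condensation between a non-enolisable aldehyde and a ketone that can enolise only at its methyl group; E1cB dehydration should give the (E)-enone.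

Step 6
Reactants: 8 (E)-6-(2,2-dimethoxyethyl)-2,2,8,8-tetramethoxy-6-methyloct-4-en-3-one
Product: 9 (3S,4E)-6-(2,2-dimethoxyethyl)-2,2,8,8-tetramethoxy-6-methyloct-4-en-3-ol
Conditions: (R)-2-methyl-CBS-oxazaborolidine (20 mol%), catecholborane, toluene, −78 °C
Reagents that add atoms: none
Why: Corey–Bakshi–Shibata reduction; with the ketal carbon as the large group the (R)-catalyst should deliver hydride to the face that gives the (3S) carbinol (C7).

Step 7
Reactants: 9 (3S,4E)-6-(2,2-dimethoxyethyl)-2,2,8,8-tetramethoxy-6-methyloct-4-en-3-ol; 10 isobutyryl chloride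
Product: 11 (3S,4E)-6-(2,2-dimethoxyethyl)-2,2,8,8-tetramethoxy-6-methyloct-4-en-3-yl 2-methylpropanoate
Conditions: pyridine, DMAP (cat.), CH2Cl2, 0 → 23 °C
Reagents that add atoms: none
Why: Acylation of the secondary allylic alcohol with retention at C7.

Step 8
Reactants: 11 (3S,4E)-6-(2,2-dimethoxyethyl)-2,2,8,8-tetramethoxy-6-methyloct-4-en-3-yl 2-methylpropanoate
Product: 14 (3R,4E)-3-[4,4-dimethoxy-2-(2,2-dimethoxyethyl)butan-2-yl]-6,6-dimethoxy-2,2-dimethylhept-4-enoic acid, via silyl ketene acetal 12 (not isolated), via trimethylsilyl ester 13 (not isolated)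
Conditions: LiN(i-Pr)2, THF, −78 °C; Me3SiCl/Et3N, −78 → 60 °C; pH 5 citrate buffer, 0 °C
Reagents that add atoms: none
Why: Ireland–Claisen rearrangement through a chair with the ketal substituent on C7 equatorial; it should transfer the (7S) carbinol configuration to (5R) at the new C4–C5 bond and give the (E)-alkene (the ketene acetal is symmetric, so no enolate geometry is involved).

Step 9
Reactants: 14 (3R,4E)-3-[4,4-dimethoxy-2-(2,2-dimethoxyethyl)butan-2-yl]-6,6-dimethoxy-2,2-dimethylhept-4-enoic acid
Product: 15 (4R)-4-[4,4-dimethoxy-2-(2,2-dimethoxyethyl)butan-2-yl]-5-(1-iodo-2,2-dimethoxypropyl)-3,3-dimethyloxolan-2-one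
Conditions: I2, NaHCO3, MeCN, 0 °C, dark
Reagents that add atoms: iodine (II)
Why: 5-exo iodolactonisation (anti addition, oxygen to C6 because the ketal disfavours charge at C7); the configurations formed at C6 and C7 do not matter because both are erased in steps 10 and 11.

Step 10
Reactants: 15 (4R)-4-[4,4-dimethoxy-2-(2,2-dimethoxyethyl)butan-2-yl]-5-(1-iodo-2,2-dimethoxypropyl)-3,3-dimethyloxolan-2-one
Product: 16 (4R,5E)-4-[4,4-dimethoxy-2-(2,2-dimethoxyethyl)butan-2-yl]-5-(2,2-dimethoxypropylidene)-3,3-dimethyloxolan-2-one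
Conditions: DBU, toluene, 90 °C
Reagents that add atoms: none
Why: E2 dehydroiodination; H6 is the only hydrogen β to the iodide, so the exocyclic enol lactone is the only possible alkene (anti elimination should give the E isomer, but the geometry is of no consequence).

Step 11
Reactants: 16 (4R,5E)-4-[4,4-dimethoxy-2-(2,2-dimethoxyethyl)butan-2-yl]-5-(2,2-dimethoxypropylidene)-3,3-dimethyloxolan-2-one
Product: 17 (4R,5R)-4-[4,4-dimethoxy-2-(2,2-dimethoxyethyl)butan-2-yl]-5-(2,2-dimethoxypropyl)-3,3-dimethyloxolan-2-one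
Conditions: H2 (3 atm), Rh/Al2O3 (5 wt% Rh), EtOAc, 23 °C
Reagents that add atoms: none
Why: Heterogeneous hydrogenation of the enol lactone from the ring face opposite the quaternary C10 substituent on C5 should place H6 trans to C10 and so give the cis (6R) lactone, which a direct reductive removal of iodine from 15 would not secure.

Step 12
Reactants: 17 (4R,5R)-4-[4,4-dimethoxy-2-(2,2-dimethoxyethyl)butan-2-yl]-5-(2,2-dimethoxypropyl)-3,3-dimethyloxolan-2-one
Product: 18 3-[(2R,3R)-4,4-dimethyl-5-oxo-2-(2-oxopropyl)oxolan-3-yl]-3-methylpentanedial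
Conditions: TFA/H2O (1:1), CHCl3, 0 °C
Reagents that add atoms: water (O)
Why: Acid hydrolysis of the ketal and both acetals under cold, weakly nucleophilic conditions that a β-acyloxy ketone tolerates; the keto-dialdehyde is used at once.

Step 13
Reactants: 18 3-[(2R,3R)-4,4-dimethyl-5-oxo-2-(2-oxopropyl)oxolan-3-yl]-3-methylpentanedial
Product: 20 bridged lactol aldehyde (5R,6R,8S,9R,10R), via aldol 19 (not isolated)
Conditions: (R)-proline (30 mol%), DMSO/CHCl3 (1:4), 23 °C
Reagents that add atoms: none
Why: Proposed new method: (R)-proline condenses with one CH2CHO arm to an (E)-enamine whose α-carbon C9 adds to the C8 methyl ketone (activated by the hydrogen bond from the carboxylic acid), and the tertiary C8 hydroxyl then adds to the aldehyde of the other arm to give lactol 20; the closest known reaction type is the proline-catalysed 6-enolexo aldol cyclisation of dialdehydes and keto-aldehydes, which has not been used to choose between two diastereotopic aldehyde arms with a lactol as the trap. Ring B closes in the 6-(enolexo)-exo-trig mode through a chair, and the lactol ring closes by 6-exo-trig addition of the hydroxyl to C2. C10 is set by the choice of arm: in the chair that keeps the C4 substituent on C5 equatorial the leftover arm is axial only in the required (10R) epimer, only an axial arm can reach the C8 oxygen, and lactol formation therefore withdraws this isomer while the other aldols can return to 18 by retro-aldol reaction. C9 is set by attack on the enamine face syn to the carboxylic acid, for which (R)-proline is the matched enantiomer, and is held by the equatorial preference of the formyl group; C8 is set because the ketone oxygen, not the methyl group, takes the axial site 1,3 to the axial arm. The step needs aldehyde-enamine donors to win over ketone enamines and must avoid β-elimination of the C6 carboxylate: aldehydes form enamines faster than the methyl ketone, an aldehyde enamine could reach the other aldehyde only through a four-membered ring and so has only the six-membered path to C8, and the zwitterionic catalyst keeps the medium too weakly basic for E1cB loss of the acyloxy group.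

Step 14
Reactants: 20 bridged lactol aldehyde (5R,6R,8S,9R,10R)
Product: 21 4-methoxybenzyl acetal of 20 at C2
Conditions: 4-MeOC6H4CH2OH, PPTS (cat.), 4 Å MS, CH2Cl2, 23 °C
Reagents that add atoms: 4-methoxybenzyl alcohol (COc1ccc(CO)cc1)
Why: Acid-catalysed exchange of the lactol hydroxyl through the cyclic oxocarbenium ion; the C11 aldehyde, flanked by two quaternary carbons, should not form a stable acetal.

Step 15
Reactants: 21 4-methoxybenzyl acetal of 20 at C2; 22 2-(trimethylsilyloxy)buta-1,3-diene
Product: 23 (11S)-β-hydroxy enone with side chain C9–CH(OH)–CH2–C(=O)–CH=CH2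
Conditions: 22, MeLi, THF, 0 °C; then 21, −78 °C; pH 7 buffer
Reagents that add atoms: none
Why: Aldol addition of the lithium enolate of methyl vinyl ketone (released from its silyl enol ether by MeLi); attack anti to the larger C10 branch of C9, with the carbonyl oxygen near the C8 ring oxygen (the chelate and the open 1,2-induction models agree), should give the (11S) carbinol.

Step 16
Reactants: 23 (11S)-β-hydroxy enone with side chain C9–CH(OH)–CH2–C(=O)–CH=CH2
Product: 24 diol with side chain C9–CH(OH)–CH2–C(CH3)(OH)–CH=CH2 (11S,13R)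
Conditions: MeMgBr (3 equiv.), CH2Cl2/Et2O, −78 °C
Reagents that add atoms: methylmagnesium bromide (C[Mg]Br)
Why: Chelate-controlled 1,2-addition of the Grignard reagent to the magnesium aldolate: axial attack on the six-membered O11–Mg–O13 chelate, with the bulky C11 substituent equatorial, should place the methyl group axial and the vinyl group equatorial, which is the (13R) syn-diol.

Step 17
Reactants: 24 diol with side chain C9–CH(OH)–CH2–C(CH3)(OH)–CH=CH2 (11S,13R)
Product: 26 C3 allyl ester with free 6-OH 11-OH 13-OH, via potassium carboxylate 25 (not isolated)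
Conditions: KOH (1.2 equiv.), MeOH/H2O, 40 °C; evaporate; CH2=CHCH2Br, KHCO3, DMF, 23 °C
Reagents that add atoms: potassium hydroxide ([K+].[OH-]); allyl bromide (C=CCBr)
Why: Saponification of the γ-lactone and O-alkylation of the carboxylate salt before it can relactonise; the acetal at C2 is stable to base, so the γ-lactone is opened while no second lactone is present.

Step 18
Reactants: 26 C3 allyl ester with free 6-OH 11-OH 13-OH
Product: 27 6,11-bis(triethylsilyl) ether of 26
Conditions: Et3SiCl, imidazole, DMAP (cat.), DMF, 40 °C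
Reagents that add atoms: chlorotriethylsilane (CC[Si](Cl)(CC)CC)
Why: Silylation of the two secondary alcohols (the tertiary allylic alcohol should stay free); a silyl triflate is avoided because it could activate the acetal at C2.

Step 19
Reactants: 27 6,11-bis(triethylsilyl) ether of 26
Product: 28 C2 lactol
Conditions: DDQ, CH2Cl2/pH 7 buffer, 0 → 23 °C
Reagents that add atoms: none
Why: Oxidative cleavage of the 4-methoxybenzyl acetal (benzylic hydride abstraction, then hydrolysis) under neutral conditions that spare silyl ethers, the allyl ester and the tertiary allylic alcohol.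

Step 20
Reactants: 28 C2 lactol
Product: 29 δ-lactone (O8–C2=O) bis(triethylsilyl) ether allyl ester
Conditions: TEMPO (20 mol%), PhI(OAc)2, CH2Cl2, 23 °C
Reagents that add atoms: none
Why: Oxoammonium oxidation of a lactol to the lactone; the only other free hydroxyl is tertiary and cannot be oxidised.

Step 21
Reactants: 29 δ-lactone (O8–C2=O) bis(triethylsilyl) ether allyl ester
Product: 30 allyl ester of the target
Conditions: HF·pyridine, pyridine, THF, 0 → 23 °C
Reagents that add atoms: none
Why: Buffered fluoride cleavage of the two triethylsilyl ethers; no alkoxide is generated, which guards against attack of the 6-hydroxyl on the neighbouring δ-lactone.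

Step 22
Reactants: 30 allyl ester of the target
Product: 31 CNP0297019.1 (5R,6R,8S,9S,10R,11S,13R)
Conditions: Pd(PPh3)4 (5 mol%), morpholine, THF, 23 °C; pH 5 buffer
Reagents that add atoms: none
Why: Tsuji–Trost deallylation through a π-allyl palladium complex trapped by morpholine; the near-neutral conditions should spare the δ-lactone, the tertiary allylic alcohol and the hydroxy acid.

## Compound list

1 | methyl cyclopent-3-ene-1-carboxylate | COC(=O)C1CC=CC1 | starting material
2 | methyl 1-methylcyclopent-3-ene-1-carboxylate | COC(=O)C1(C)CC=CC1 | intermediate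
3 | methyl 2-methyl-4-oxo-2-(2-oxoethyl)butanoate | COC(=O)C(C)(CC=O)CC=O | intermediate (not isolated)
4 | methyl 4,4-dimethoxy-2-(2,2-dimethoxyethyl)-2-methylbutanoate | COC(=O)C(C)(CC(OC)OC)CC(OC)OC | intermediate
5 | 4,4-dimethoxy-2-(2,2-dimethoxyethyl)-2-methylbutan-1-ol | OCC(C)(CC(OC)OC)CC(OC)OC | intermediate
6 | 4,4-dimethoxy-2-(2,2-dimethoxyethyl)-2-methylbutanal | O=CC(C)(CC(OC)OC)CC(OC)OC | intermediate
7 | 3,3-dimethoxybutan-2-one | CC(=O)C(C)(OC)OC | starting material
8 | (E)-6-(2,2-dimethoxyethyl)-2,2,8,8-tetramethoxy-6-methyloct-4-en-3-one | CC(OC)(OC)C(=O)/C=C/C(C)(CC(OC)OC)CC(OC)OC | intermediate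
9 | (3S,4E)-6-(2,2-dimethoxyethyl)-2,2,8,8-tetramethoxy-6-methyloct-4-en-3-ol | CC(OC)(OC)[C@@H](O)/C=C/C(C)(CC(OC)OC)CC(OC)OC | intermediate
10 | isobutyryl chloride | CC(C)C(Cl)=O | starting material
11 | (3S,4E)-6-(2,2-dimethoxyethyl)-2,2,8,8-tetramethoxy-6-methyloct-4-en-3-yl 2-methylpropanoate | CC(OC)(OC)[C@@H](OC(=O)C(C)C)/C=C/C(C)(CC(OC)OC)CC(OC)OC | intermediate
12 | trimethylsilyl ketene acetal of 11 | CC(OC)(OC)[C@@H](OC(O[Si](C)(C)C)=C(C)C)/C=C/C(C)(CC(OC)OC)CC(OC)OC | intermediate (not isolated)
13 | trimethylsilyl ester of 14 | CC(OC)(OC)/C=C/[C@H](C(C)(CC(OC)OC)CC(OC)OC)C(C)(C)C(=O)O[Si](C)(C)C | intermediate (not isolated)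
14 | (3R,4E)-3-[4,4-dimethoxy-2-(2,2-dimethoxyethyl)butan-2-yl]-6,6-dimethoxy-2,2-dimethylhept-4-enoic acid (C5 R) | CC(OC)(OC)/C=C/[C@H](C(C)(CC(OC)OC)CC(OC)OC)C(C)(C)C(=O)O | intermediate
15 | (4R)-4-[4,4-dimethoxy-2-(2,2-dimethoxyethyl)butan-2-yl]-5-(1-iodo-2,2-dimethoxypropyl)-3,3-dimethyloxolan-2-one; C6 and C7 as formed | CC(OC)(OC)C(I)C1OC(=O)C(C)(C)[C@H]1C(C)(CC(OC)OC)CC(OC)OC | intermediate
16 | (4R,5E)-4-[4,4-dimethoxy-2-(2,2-dimethoxyethyl)butan-2-yl]-5-(2,2-dimethoxypropylidene)-3,3-dimethyloxolan-2-one | CC(OC)(OC)/C=C1/OC(=O)C(C)(C)[C@H]1C(C)(CC(OC)OC)CC(OC)OC | intermediate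
17 | (4R,5R)-4-[4,4-dimethoxy-2-(2,2-dimethoxyethyl)butan-2-yl]-5-(2,2-dimethoxypropyl)-3,3-dimethyloxolan-2-one (cis; C5 R, C6 R) | CC(OC)(OC)C[C@H]1OC(=O)C(C)(C)[C@H]1C(C)(CC(OC)OC)CC(OC)OC | intermediate
18 | 3-[(2R,3R)-4,4-dimethyl-5-oxo-2-(2-oxopropyl)oxolan-3-yl]-3-methylpentanedial (key-step precursor) | CC(=O)C[C@H]1OC(=O)C(C)(C)[C@H]1C(C)(CC=O)CC=O | intermediate
19 | aldol: ring B closed; 8-hydroxy; 9-formyl; C10 bears CH3 and CH2CHO; cis-fused C3/O6 γ-lactone; 5R,6R,8S,9R,10R | O=CC[C@@]1(C)[C@@H](C=O)[C@@](C)(O)C[C@H]2OC(=O)C(C)(C)[C@@H]12 | intermediate (not isolated)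
20 | bridged lactol aldehyde: O8 closed onto C2 (C2 hydroxyl, either anomer); C11 formyl on C9; cis-fused γ-lactone; 5R,6R,8S,9R,10R (key-step product) | O=C[C@@H]1[C@]2(C)CC(O)O[C@@]1(C)C[C@@H]3[C@H]2C(C)(C)C(=O)O3 | intermediate
21 | 4-methoxybenzyl acetal of 20 at C2 | O=C[C@@H]1[C@]2(C)CC(OCc4ccc(OC)cc4)O[C@@]1(C)C[C@@H]3[C@H]2C(C)(C)C(=O)O3 | intermediate
22 | 2-(trimethylsilyloxy)buta-1,3-diene | C=CC(=C)O[Si](C)(C)C | starting material
23 | β-hydroxy enone: side chain C9–CH(OH)–CH2–C(=O)–CH=CH2 on the core of 21; 5R,6R,8S,9S,10R,11S | C=CC(=O)C[C@H](O)[C@@H]1[C@]2(C)CC(OCc4ccc(OC)cc4)O[C@@]1(C)C[C@@H]3[C@H]2C(C)(C)C(=O)O3 | intermediate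
24 | diol: side chain C9–CH(OH)–CH2–C(CH3)(OH)–CH=CH2; γ-lactone and C2 acetal retained; 11S,13R | C=C[C@](C)(O)C[C@H](O)[C@@H]1[C@]2(C)CC(OCc4ccc(OC)cc4)O[C@@]1(C)C[C@@H]3[C@H]2C(C)(C)C(=O)O3 | intermediate
25 | potassium C3 carboxylate of 24 with free 6-hydroxyl | C=C[C@](C)(O)C[C@H](O)[C@@H]1[C@]2(C)CC(OCc3ccc(OC)cc3)O[C@@]1(C)C[C@@H](O)[C@H]2C(C)(C)C(=O)[O-].[K+] | intermediate (not isolated)
26 | C3 allyl ester with free 6-, 11- and 13-hydroxyls; C2 acetal retained | C=C[C@](C)(O)C[C@H](O)[C@@H]1[C@]2(C)CC(OCc3ccc(OC)cc3)O[C@@]1(C)C[C@@H](O)[C@H]2C(C)(C)C(=O)OCC=C | intermediate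
27 | 6,11-bis(triethylsilyl) ether of 26 | C=C[C@](C)(O)C[C@H](O[Si](CC)(CC)CC)[C@@H]1[C@]2(C)CC(OCc3ccc(OC)cc3)O[C@@]1(C)C[C@@H](O[Si](CC)(CC)CC)[C@H]2C(C)(C)C(=O)OCC=C | intermediate
28 | C2 lactol from 27 | C=C[C@](C)(O)C[C@H](O[Si](CC)(CC)CC)[C@@H]1[C@]2(C)CC(O)O[C@@]1(C)C[C@@H](O[Si](CC)(CC)CC)[C@H]2C(C)(C)C(=O)OCC=C | intermediate
29 | δ-lactone (O8–C2=O); 6,11-bis(triethylsilyl) ether; C3 allyl ester | C=C[C@](C)(O[H])C[C@H](O[Si](CC)(CC)CC)[C@@H]1[C@]2(C)CC(=O)O[C@@]1(C)C[C@@H](O[Si](CC)(CC)CC)[C@H]2C(C)(C)C(=O)OCC=C | intermediate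
30 | allyl ester of the target | C=C[C@](C)(O)C[C@H](O)[C@@H]1[C@]2(C)CC(=O)O[C@@]1(C)C[C@@H](O)[C@H]2C(C)(C)C(=O)OCC=C | intermediate
31 | CNP0297019.1 (5R,6R,8S,9S,10R,11S,13R) | C=C[C@](C)(O)C[C@H](O)[C@@H]1[C@]2(C)CC(=O)O[C@@]1(C)C[C@@H](O)[C@H]2C(C)(C)C(=O)O | target

Total step count: 22. Longest linear sequence: 22 steps (from 1; compounds 7, 10 and 22 are purchased).

## Steps most likely to fail

1. Step 13 (proposed new method). What may go wrong: the two diastereotopic arms are not discriminated well enough, or material is lost through dehydration of the aldol or β-elimination of the C6 carboxylate. Fallback with known chemistry, setting out from 18: dibenzylammonium trifluoroacetate in benzene at 50 °C (amine-salt aldol condensation of a keto-aldehyde to a cyclohexenecarbaldehyde) closes ring B with loss of water and should give cyclohexenecarbaldehyde F1 together with its C10 epimer, which is removed by chromatography, so that no discrimination between the arms is asked for. 4-Methoxybenzyl alcohol with Bi(NO3)3·5H2O (cat.) in CH2Cl2 then forms the hemiacetal of the remaining arm aldehyde, whose hydroxyl adds to C8 of the enal (oxa-conjugate addition) with protonation at C9 to the equatorial formyl group. The fallback comes back to the route at 21.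

2. Step 16. What may go wrong: weak 1,3-induction if the magnesium chelate is not rigid, retro-aldol cleavage of the aldolate, or conjugate addition to the vinyl ketone. Fallback, setting out from 21: CH2=C(CH3)CH2MgCl in THF at −78 °C should give homoallylic alcohol F2 with the same facial sense at C11 as in step 15. NaN(SiMe3)2 and Boc2O give tert-butyl carbonate F3. IBr in toluene at −85 °C closes a six-membered carbonate onto C13 with the C11 substituent and the iodomethyl group cis, giving iodocarbonate F4. K2CO3 in MeOH gives epoxy alcohol F5, and Me3S+ I−/n-BuLi in THF (−10 → 23 °C) opens the epoxide at CH2 and eliminates dimethyl sulfide to the vinyl carbinol. Here C13 is set by intramolecular oxygen delivery instead of by addition to a ketone, and the fallback comes back to the route at 24.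

3. Step 10. What may go wrong: slow or incomplete anti elimination, because the antiperiplanar conformer places the ketal carbon gauche to C5. Fallback, setting out from 14: Pd(OAc)2 (10 mol%), NaOAc and O2 in DMSO at 60 °C (oxypalladation of the carboxylate at C6, then β-hydride elimination, for which H6 is the only hydrogen available) should give (Z)-enol lactone F6 without a halide intermediate. Hydrogenation under the conditions of step 11 then comes back to the route at 17.

## Further compounds

F1 | step 13 | (5R,6R,10R)-cyclohexenecarbaldehyde: C8=C9 enal in ring B; free CH2CHO arm on C10; cis-fused γ-lactone | O=CC[C@@]1(C)C(C=O)=C(C)C[C@H]2OC(=O)C(C)(C)[C@@H]12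
F2 | step 16 | (11S)-homoallylic alcohol: side chain C9–CH(OH)–CH2–C(CH3)=CH2 on the core of 21 | C=C(C)C[C@H](O)[C@@H]1[C@]2(C)CC(OCc4ccc(OC)cc4)O[C@@]1(C)C[C@@H]3[C@H]2C(C)(C)C(=O)O3
F3 | step 16 | tert-butyl carbonate of F2 | C=C(C)C[C@H](OC(=O)OC(C)(C)C)[C@@H]1[C@]2(C)CC(OCc4ccc(OC)cc4)O[C@@]1(C)C[C@@H]3[C@H]2C(C)(C)C(=O)O3
F4 | step 16 | (11S,13R)-cyclic iodocarbonate: 4-(iodomethyl)-4-methyl-1,3-dioxan-2-one spanning O11 and O13 | IC[C@@]4(C)C[C@H](OC(=O)O4)[C@@H]1[C@]2(C)CC(OCc5ccc(OC)cc5)O[C@@]1(C)C[C@@H]3[C@H]2C(C)(C)C(=O)O3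
F5 | step 16 | (11S,13R)-epoxy alcohol: C13–C14 epoxide with free 11-hydroxyl | C[C@]4(CO4)C[C@H](O)[C@@H]1[C@]2(C)CC(OCc5ccc(OC)cc5)O[C@@]1(C)C[C@@H]3[C@H]2C(C)(C)C(=O)O3
F6 | step 10 | (4R,5Z)-4-[4,4-dimethoxy-2-(2,2-dimethoxyethyl)butan-2-yl]-5-(2,2-dimethoxypropylidene)-3,3-dimethyloxolan-2-one | CC(OC)(OC)/C=C1\OC(=O)C(C)(C)[C@H]1C(C)(CC(OC)OC)CC(OC)OC
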